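**Retrosynthetic overview**
1. Target 18 ⇐ diphenol 16 by 6-O-geranylation, placed last because the geranyl alkenes would not survive the oxidant; 16 ⇐ triacetate 15 by cleavage of the two aryl acetates only.
2. 15 ⇐ achiral methyl 2-[(E)-prop-1-enyl]benzoate 9: one enantioselective oxylactonisation with a chiral aryl-λ3-iodane forms the O2–C3 bond, closes the lactone (ring B), installs the C4 acetate and sets C3 and C4.
3. Enabling feature: on arene ring A the ester carbonyl (C1, on C8a) is ortho to the C3=C4 propenyl group (on C4a), so its oxygen reaches C3 in a 6-endo closure; the cis C3–O/C4–OAc pair of ring B is the net syn dioxygenation of that E-alkene.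
4. 9 ⇐ aryl iodide 7 + propenylboronate 8 (Suzuki–Miyaura); 7 ⇐ acid 5 by carboxylate-directed C–H iodination; 5 ⇐ isovanillin 1 (Baeyer–Villiger/Dakin, Kolbe–Schmitt, acetylation); iodane 13 ⇐ 2-iodoresorcinol 10 + methyl (R)-lactate 11.
5. Ring order: ring A is bought with isovanillin; ring B is the only ring made, in the key step.

Key step: step 9

Assumption: the (S,S)-iodane 13 is taken to deliver both oxygen atoms to the alkene face that leads to the (3R,4R) lactone, by transposing the sense of induction of lactate-based aryl-λ3-iodanes with styrenes; should the sense be the reverse for 9, the enantiomeric iodane from methyl (S)-lactate is used and nothing else changes.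

**Route**

Step 1
Reactants: 1 isovanillin
Product: 3 4-methoxyresorcinol, via aryl formate 2 (not isolated)
Conditions: mCPBA (1.2 equiv), CH2Cl2, 0 °C → rt; then MeOH, Et3N (cat.), rt
Reagents that add atoms: mCPBA (3-chloroperoxybenzoic acid), O=C(OO)c1cccc(Cl)c1
Why: Baeyer–Villiger (Dakin-type) oxidation, in which the electron-rich aryl group para to the methoxy group migrates to give formate 2, whose base-catalysed methanolysis frees the phenol; no stereocentre is formed.

Step 2
Reactants: 3 4-methoxyresorcinol
Product: 4 2,4-dihydroxy-5-methoxybenzoic acid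
Conditions: KHCO3 (5 equiv), H2O, CO2 (1 atm), 100 °C; then aq HCl
Reagents that add atoms: carbon dioxide, O=C=O (from the CO2 atmosphere and from KHCO3, [K+].OC([O-])=O)
Why: Kolbe–Schmitt carboxylation of a resorcinol, which should occur at the carbon ortho to one hydroxyl and para to the other (the usual β-resorcylic acid regiochemistry) and not at the crowded carbon between the two hydroxyls.

Step 3
Reactants: 4 2,4-dihydroxy-5-methoxybenzoic acid
Product: 5 2,4-diacetoxy-5-methoxybenzoic acid
Conditions: Ac2O, H2SO4 (cat.), 50 °C; then H2O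
Reagents that add atoms: acetic anhydride, CC(=O)OC(C)=O
Why: acid-catalysed O-acetylation of both phenols (any mixed anhydride at the acid is hydrolysed on quench); the acetates turn the two strong donors into weak ones, which steps 4 and 9 both need.

Step 4
Reactants: 5 2,4-diacetoxy-5-methoxybenzoic acid
Product: 6 2,4-diacetoxy-6-iodo-5-methoxybenzoic acid
Conditions: [Cp*Ir(H2O)3]SO4 (3 mol %), NIS (1.5 equiv), HFIP, 40 °C
Reagents that add atoms: N-iodosuccinimide, O=C1CCC(=O)N1I
Why: carboxylate-directed ortho C–H iodination with a trivalent iridium catalyst, where cyclometalation can occur only at the single free ortho C–H (between CO2H and OMe) and NIS iodinates the iridacycle; any background electrophilic iodination should also go ortho to the methoxy group, the only strong donor left, that is to the same carbon.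

Step 5
Reactants: 6 2,4-diacetoxy-6-iodo-5-methoxybenzoic acid
Product: 7 methyl 2,4-diacetoxy-6-iodo-5-methoxybenzoate
Conditions: TMSCHN2, toluene/MeOH (4:1), 0 °C → rt
Reagents that add atoms: trimethylsilyldiazomethane, C[Si](C)(C)C=[N+]=[N-] (supplies the methyl carbon)
Why: diazoalkane esterification alkylates the carboxylate oxygen, so it is insensitive to the steric blockade of the 2,6-disubstituted carbonyl carbon, and the neutral conditions leave the aryl acetates alone.

Step 6
Reactants: 7 methyl 2,4-diacetoxy-6-iodo-5-methoxybenzoate; 8 (E)-prop-1-enylboronic acid pinacol ester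
Product: 9 methyl 2,4-diacetoxy-5-methoxy-6-[(E)-prop-1-enyl]benzoate
Conditions: Pd(OAc)2 (5 mol %), SPhos (10 mol %), K3PO4 (anhydrous, 2 equiv), toluene, 80 °C
Reagents that add atoms: none
Why: Suzuki–Miyaura coupling with a bulky biarylphosphine for the di-ortho-substituted iodide under anhydrous conditions that should spare the aryl acetates; transmetalation and reductive elimination proceed with retention, so the E geometry of 8 is carried into 9.

Step 7
Reactants: 10 2-iodoresorcinol; 11 methyl (R)-lactate (2.2 equiv)
Product: 12 dimethyl (2S,2'S)-2,2'-[(2-iodo-1,3-phenylene)bis(oxy)]dipropanoate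
Conditions: PPh3, DIAD, THF, 0 °C → rt
Reagents that add atoms: none
Why: double Mitsunobu etherification in which each aryl–O–C bond forms by SN2 inversion at the lactate carbon, so the (R)-lactate gives the (S,S)-diether.

Step 8
Reactants: 12 dimethyl (2S,2'S)-2,2'-[(2-iodo-1,3-phenylene)bis(oxy)]dipropanoate
Product: 13 (S,S)-lactate-derived aryl-λ3-iodane diacetate
Conditions: AcOOH (32 wt % in AcOH), AcOH, rt
Reagents that add atoms: peracetic acid, CC(=O)OO; acetic acid, CC(=O)O
Why: standard oxidation of an aryl iodide to the (diacetoxyiodo)arene with peracetic acid in acetic acid; the lactate stereocentres are not involved.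

Step 9
Reactants: 9 methyl 2,4-diacetoxy-5-methoxy-6-[(E)-prop-1-enyl]benzoate; 13 (S,S)-lactate-derived aryl-λ3-iodane diacetate (1.3 equiv)
Product: 15 (3R,4R)-5-methoxy-3-methyl-1-oxoisochromane-4,6,8-triyl triacetate, via iodanyl lactonium ion 14 (not isolated)
Conditions: BF3·OEt2 (2.5 equiv), AcOH (10 equiv), CH2Cl2, −78 → −40 °C
Reagents that add atoms: acetic acid, CC(=O)O (in exchange with the acetate ligands of 13; this acetate pool supplies the C4 acetoxy group)
Why: Enantioselective oxylactonisation of an ortho-alkenylbenzoate with a lactate-derived aryl-λ3-iodane (closest known type: the endo-selective hypervalent-iodine oxylactonisation that gives 4-acyloxy-3-alkylisochroman-1-ones): BF3 ionises 13 to ArI(OAc)+, which adds to one face of the C3=C4 bond, and the ester carbonyl oxygen opens this iodonium-type complex at C3 anti to iodine, forming the O2–C3 bond and ring B in a 6-endo closure to give lactonium ion 14 with the iodanyl group on benzylic C4. Acetate then displaces the aryl-λ3-iodanyl hypernucleofuge at C4 by SN2 with inversion, and the O-methyl group of the lactonium ion is lost to acetate as methyl acetate. C3 is set by reagent control (the C2-symmetric lactate arms of 13 choose the alkene face and anti attack fixes 3R), and C4 follows stereospecifically, because anti addition plus one inversion equals net syn dioxygenation of the E-alkene, hence the 3,4-cis (3R,4R) lactone. The step needs 6-endo over 5-exo attack and SN2 over SN1 at C4; both should be secured because the flanking C5 methoxy and C8a ester groups twist the alkene out of conjugation and the two aryl acetates sit meta to C4a, so C4 has little benzylic-cation character, while the ester oxygen reaches C3 more easily than C4. The same acetates keep ring A and the phenols inert to the oxidant, and C4 leaves the step already acetylated, so a free C4 hydroxyl (which could translactonise to the phthalide) never appears.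

Step 10
Reactants: 15 (3R,4R)-5-methoxy-3-methyl-1-oxoisochromane-4,6,8-triyl triacetate
Product: 16 (3R,4R)-6,8-dihydroxy-5-methoxy-3-methyl-1-oxoisochroman-4-yl acetate
Conditions: NH4OAc (10 equiv), MeOH/H2O (9:1), rt
Reagents that add atoms: none
Why: chemoselective methanolysis of aryl acetates (phenoxide leaving groups) under near-neutral ammonium acetate catalysis, conditions under which an alkyl acetate and the lactone should not be cleaved; the stereocentres are untouched.

Step 11
Reactants: 16 (3R,4R)-6,8-dihydroxy-5-methoxy-3-methyl-1-oxoisochroman-4-yl acetate; 17 geranyl bromide (1.05 equiv)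
Product: 18 (3R,4R)-6-(geranyloxy)-8-hydroxy-5-methoxy-3-methyl-1-oxoisochroman-4-yl acetate (CNP0251645.2)
Conditions: K2CO3 (1.1 equiv), acetone, rt
Reagents that add atoms: none
Why: Williamson etherification in which the C6 hydroxyl, para to the lactone carbonyl and not hydrogen-bonded, is the more acidic phenol and the only one alkylated with one equivalent of mild base, whereas the C8 hydroxyl is held in a hydrogen bond to the C1 carbonyl; SN2 at the primary allylic bromide keeps the 2E geometry.

**Compound list**
1 | isovanillin (3-hydroxy-4-methoxybenzaldehyde) | COc1ccc(C=O)cc1O | starting material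
2 | 3-hydroxy-4-methoxyphenyl formate | COc1ccc(OC=O)cc1O | intermediate
3 | 4-methoxyresorcinol (4-methoxybenzene-1,3-diol) | COc1ccc(O)cc1O | intermediate
4 | 2,4-dihydroxy-5-methoxybenzoic acid | COc1cc(C(=O)O)c(O)cc1O | intermediate
5 | 2,4-diacetoxy-5-methoxybenzoic acid | COc1cc(C(=O)O)c(OC(C)=O)cc1OC(C)=O | intermediate
6 | 2,4-diacetoxy-6-iodo-5-methoxybenzoic acid | COc1c(I)c(C(=O)O)c(OC(C)=O)cc1OC(C)=O | intermediate
7 | methyl 2,4-diacetoxy-6-iodo-5-methoxybenzoate | COc1c(I)c(C(=O)OC)c(OC(C)=O)cc1OC(C)=O | intermediate
8 | (E)-prop-1-enylboronic acid pinacol ester | C/C=C/B1OC(C)(C)C(C)(C)O1 | starting material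
9 | methyl 2,4-diacetoxy-5-methoxy-6-[(E)-prop-1-enyl]benzoate | COc1c(/C=C/C)c(C(=O)OC)c(OC(C)=O)cc1OC(C)=O | intermediate
10 | 2-iodoresorcinol (2-iodobenzene-1,3-diol) | Oc1cccc(O)c1I | starting material
11 | methyl (R)-lactate | C[C@@H](O)C(=O)OC | starting material
12 | dimethyl (2S,2'S)-2,2'-[(2-iodo-1,3-phenylene)bis(oxy)]dipropanoate | C[C@H](Oc1cccc(O[C@@H](C)C(=O)OC)c1I)C(=O)OC | intermediate
13 | dimethyl (2S,2'S)-2,2'-{[2-(diacetoxy-λ3-iodanyl)-1,3-phenylene]bis(oxy)}dipropanoate | C[C@H](Oc1cccc(O[C@@H](C)C(=O)OC)c1I(OC(C)=O)OC(C)=O)C(=O)OC | intermediate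
14 | (3R,4S)-6,8-diacetoxy-4-[acetoxy(aryl)-λ3-iodanyl]-1,5-dimethoxy-3-methyl-3,4-dihydroisochromenylium acetoxytrifluoroborate (aryl = 2,6-bis[(S)-1-methoxy-1-oxopropan-2-yloxy]phenyl) | COc1c(OC(C)=O)cc(OC(C)=O)c2c1[C@H](I(OC(C)=O)c1c(O[C@@H](C)C(=O)OC)cccc1O[C@@H](C)C(=O)OC)[C@@H](C)OC2=[O+]C.CC(=O)O[B-](F)(F)F | intermediate
15 | (3R,4R)-5-methoxy-3-methyl-1-oxoisochromane-4,6,8-triyl triacetate | COc1c(OC(C)=O)cc(OC(C)=O)c2c1[C@@H](OC(C)=O)[C@@H](C)OC2=O | intermediate
16 | (3R,4R)-6,8-dihydroxy-5-methoxy-3-methyl-1-oxoisochroman-4-yl acetate | COc1c(O)cc(O)c2c1[C@@H](OC(C)=O)[C@@H](C)OC2=O | intermediate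
17 | geranyl bromide ((2E)-1-bromo-3,7-dimethylocta-2,6-diene) | BrC/C=C(\C)CCC=C(C)C | starting material
18 | (3R,4R)-6-{[(2E)-3,7-dimethylocta-2,6-dien-1-yl]oxy}-8-hydroxy-5-methoxy-3-methyl-1-oxoisochroman-4-yl acetate | COc1c(OC/C=C(\C)CCC=C(C)C)cc(O)c2c1[C@@H](OC(C)=O)[C@@H](C)OC2=O | target

**Step count and risks**

Total steps: 11 (9 on the main line, 2 for the chiral iodane). Longest linear sequence: 9 steps (steps 1–6 and 9–11, from isovanillin 1).

Steps most likely to fail:

Step 4. Cyclometalation may stall at a C–H bond that is flanked by the methoxy group, or undirected electrophilic iodination at the carbon between the two acetoxy groups may compete. Fallback, from 4 back to 6: the same C–H bond is the best site for a carboxylate-directed ortho-lithiation, where the flanking methoxy group helps. Acid 4 is persilylated (TIPSCl, imidazole, DMF) to triisopropylsilyl 5-methoxy-2,4-bis(triisopropylsilyloxy)benzoate F1. The silyl ester is cleaved (K2CO3, MeOH/H2O) to 5-methoxy-2,4-bis(triisopropylsilyloxy)benzoic acid F2. Lithiation with s-BuLi/TMEDA (THF, −78 °C; the carbon between the two bulky silyloxy groups is shielded and has no directing group) and quenching with I2 should give 6-iodo-5-methoxy-2,4-bis(triisopropylsilyloxy)benzoic acid F3. TBAF then gives 2,4-dihydroxy-6-iodo-5-methoxybenzoic acid F4, and acetylation as in step 3 returns to 6.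

Step 9. Ionisation at C4 of the alkyl-λ3-iodane (an open benzylic cation or acetoxonium participation) may erode the cis selectivity, the facial selectivity may be low, or ring A may be oxidised. Fallback, from 6 back to 15: the dioxygenation is split into two stereospecific events with a poorer nucleofuge. Iodo acid 6 is coupled with 8 under the conditions of step 6 (one more equivalent of K3PO4) to give 2,4-diacetoxy-5-methoxy-6-[(E)-prop-1-enyl]benzoic acid F5. Catalytic enantioselective 6-endo bromolactonisation (N-bromosuccinimide, cinchona-derived amino-thiocarbamate catalyst, CHCl3/toluene, −60 °C; the pseudo-enantiomer of the catalyst is chosen for the 3R series) should give the trans bromolactone (3R,4S)-4-bromo-5-methoxy-3-methyl-1-oxoisochromane-6,8-diyl diacetate F6 by anti addition, still forming the O2–C3 bond in the ring closure. SN2 displacement of the bromide with Bu4NOAc in acetone inverts C4 and returns to 15.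

Step 10. Methanolysis may fail to discriminate between the aryl acetates and the C4 acetate; loss of the C4 acetate would be followed by translactonisation to the phthalide. Fallback, from 9 back to 16: the phenols are carried through the key step as chloroacetates, which are orthogonal to the C4 acetate. Alkene 9 is treated with K2CO3 (cat.) in MeOH (aryl acetates only; the hindered methyl ester stays) to give methyl 2,4-dihydroxy-5-methoxy-6-[(E)-prop-1-enyl]benzoate F7. Chloroacetic anhydride/pyridine gives methyl 2,4-bis(chloroacetoxy)-5-methoxy-6-[(E)-prop-1-enyl]benzoate F8. The conditions of step 9 should give (3R,4R)-4-acetoxy-5-methoxy-3-methyl-1-oxoisochromane-6,8-diyl bis(chloroacetate) F9. Thiourea/NaHCO3 in EtOH/THF removes only the chloroacetates and returns to 16.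

Further compounds
F1 | step 4 | triisopropylsilyl 5-methoxy-2,4-bis(triisopropylsilyloxy)benzoate | COc1cc(C(=O)O[Si](C(C)C)(C(C)C)C(C)C)c(O[Si](C(C)C)(C(C)C)C(C)C)cc1O[Si](C(C)C)(C(C)C)C(C)C
F2 | step 4 | 5-methoxy-2,4-bis(triisopropylsilyloxy)benzoic acid | COc1cc(C(=O)O)c(O[Si](C(C)C)(C(C)C)C(C)C)cc1O[Si](C(C)C)(C(C)C)C(C)C
F3 | step 4 | 6-iodo-5-methoxy-2,4-bis(triisopropylsilyloxy)benzoic acid | COc1c(I)c(C(=O)O)c(O[Si](C(C)C)(C(C)C)C(C)C)cc1O[Si](C(C)C)(C(C)C)C(C)C
F4 | step 4 | 2,4-dihydroxy-6-iodo-5-methoxybenzoic acid | COc1c(I)c(C(=O)O)c(O)cc1O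
F5 | step 9 | 2,4-diacetoxy-5-methoxy-6-[(E)-prop-1-enyl]benzoic acid | COc1c(/C=C/C)c(C(=O)O)c(OC(C)=O)cc1OC(C)=O
F6 | step 9 | (3R,4S)-4-bromo-5-methoxy-3-methyl-1-oxoisochromane-6,8-diyl diacetate | COc1c(OC(C)=O)cc(OC(C)=O)c2c1[C@H](Br)[C@@H](C)OC2=O
F7 | step 10 | methyl 2,4-dihydroxy-5-methoxy-6-[(E)-prop-1-enyl]benzoate | COc1c(/C=C/C)c(C(=O)OC)c(O)cc1O
F8 | step 10 | methyl 2,4-bis(chloroacetoxy)-5-methoxy-6-[(E)-prop-1-enyl]benzoate | COc1c(/C=C/C)c(C(=O)OC)c(OC(=O)CCl)cc1OC(=O)CCl
F9 | step 10 | (3R,4R)-4-acetoxy-5-methoxy-3-methyl-1-oxoisochromane-6,8-diyl bis(chloroacetate) | COc1c(OC(=O)CCl)cc(OC(=O)CCl)c2c1[C@@H](OC(C)=O)[C@@H](C)OC2=O
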